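**Retrosynthetic overview**

1. The target is taken back to 7,4'-di-O-benzyl-5-O-methyl flavone 17. The 3-hydroxyl comes from C3 lithiation, borylation and oxidation, and all O-alkyl groups are removed last.
2. Ring C is opened at C4–C4a to the (Z)-β-aryloxycinnamic acid 15. The strategy rests on one feature: O1 on C8a has a single free ortho carbon, C4a, because C8 carries the quaternary 2-methylbut-3-en-2-yl group. An acyl chain held through O1–C2=C3 can therefore close onto ring A in one direction only.
3. Acid 15 is opened at O1–C2 to phenol 10 and arylpropiolate 13 (oxa-Michael addition; 13 by Sonogashira coupling).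
4. Phenol 10 comes from acetophenone 1 through an ortho-quinone methide: methyl, then vinyl, are added to the acetyl carbon. The carbonate that survives this cascade keeps the two flanking ring oxygens differentiated.
5. Rings A and B are bought as arenes; ring C is the only ring formed, in step 8.

Key step: step 8

Remark: step 6 may give some E enol ether beside the expected Z isomer; compounds 14 to 16 are written as Z, and both geometries should converge in step 8.

**Route**

Step 1
Reactants: 1 2',6'-dihydroxy-4'-methoxyacetophenone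
Product: 2 2-acetyl-5-methoxy-1,3-phenylene di-tert-butyl dicarbonate
Conditions: Boc2O (2.5 equiv), DMAP (cat.), THF, rt
Reagents that add atoms: di-tert-butyl dicarbonate, CC(C)(C)OC(=O)OC(=O)OC(C)(C)C
Why: DMAP-catalysed O-acylation of both phenols with Boc2O (carbonate protection) should go to completion because the ketone cannot compete, and it installs the two carbonates, one of which later serves as the leaving group that releases the quinone methide.

Step 2
Reactants: 2 2-acetyl-5-methoxy-1,3-phenylene di-tert-butyl dicarbonate; 3 methyllithium; 4 vinylmagnesium bromide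
Product: 8 tert-butyl [3-hydroxy-5-methoxy-2-(2-methylbut-3-en-2-yl)phenyl] carbonate, via lithium alkoxide 5 (not isolated), via carbonate-shifted lithium phenoxide 6 (not isolated), via ortho-quinone methide 7 (not isolated)
Conditions: MeLi (1.05 equiv), Et2O/THF, −78 °C; then vinylMgBr (2.5 equiv), −78 °C to rt; aq. NH4Cl
Reagents that add atoms: none
Why: 1,2-addition of MeLi to the ketone gives alkoxide 5, the neighbouring Boc group shifts to it (6), exchange to magnesium and warming expel tert-butyl carbonate to give ortho-quinone methide 7, and the vinyl Grignard reagent adds 1,4 to its exocyclic carbon with rearomatisation, a known three-component ortho-quinone methide alkylation of ortho-OBoc aryl carbonyl compounds that here builds the quaternary carbon and leaves one carbonate in place, so that the two ring oxygens emerge differentiated.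

Step 3
Reactants: 8 tert-butyl [3-hydroxy-5-methoxy-2-(2-methylbut-3-en-2-yl)phenyl] carbonate
Product: 9 tert-butyl [3-(benzyloxy)-5-methoxy-2-(2-methylbut-3-en-2-yl)phenyl] carbonate
Conditions: BnBr, K2CO3, DMF, rt
Reagents that add atoms: benzyl bromide, BrCc1ccccc1
Why: Williamson ether synthesis on the only free phenol, in which fast alkylation by the benzylic bromide should outrun carbonate transfer between the hindered phenoxide and the hindered carbonate.

Step 4
Reactants: 9 tert-butyl [3-(benzyloxy)-5-methoxy-2-(2-methylbut-3-en-2-yl)phenyl] carbonate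
Product: 10 3-(benzyloxy)-5-methoxy-2-(2-methylbut-3-en-2-yl)phenol
Conditions: K2CO3 (cat.), MeOH, rt
Reagents that add atoms: none
Why: Base-mediated methanolysis (transesterification) of the aryl tert-butyl carbonate frees the phenol that becomes O1, while the benzyl ether, the methyl ether and the alkene are inert to K2CO3 in MeOH.

Step 5
Reactants: 11 1-(benzyloxy)-4-iodobenzene; 12 methyl propiolate
Product: 13 methyl 3-[4-(benzyloxy)phenyl]prop-2-ynoate
Conditions: PdCl2(PPh3)2 (cat.), CuI (cat.), K2CO3, THF, 65 °C, excess 12 added in portions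
Reagents that add atoms: none
Why: Sonogashira coupling of the aryl iodide with methyl propiolate, run with K2CO3 instead of an amine base so that no amine adds to the propiolate, should give the arylpropiolate.

Step 6
Reactants: 10 3-(benzyloxy)-5-methoxy-2-(2-methylbut-3-en-2-yl)phenol; 13 methyl 3-[4-(benzyloxy)phenyl]prop-2-ynoate
Product: 14 methyl (Z)-3-[3-(benzyloxy)-5-methoxy-2-(2-methylbut-3-en-2-yl)phenoxy]-3-[4-(benzyloxy)phenyl]prop-2-enoate
Conditions: Cs2CO3 (0.5 equiv), DMF, 80 °C
Reagents that add atoms: none
Why: Base-mediated conjugate addition of the phenoxide to the arylpropiolate (oxa-Michael hydroaryloxylation) forms the O1–C2 bond, anti protonation of the allenolate favours the Z enol ether, and the new vinyl group sits on the side of the oxygen away from the quaternary carbon, which is the side where ring closure must occur.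

Step 7
Reactants: 14 methyl (Z)-3-[3-(benzyloxy)-5-methoxy-2-(2-methylbut-3-en-2-yl)phenoxy]-3-[4-(benzyloxy)phenyl]prop-2-enoate
Product: 15 (Z)-3-[3-(benzyloxy)-5-methoxy-2-(2-methylbut-3-en-2-yl)phenoxy]-3-[4-(benzyloxy)phenyl]prop-2-enoic acid
Conditions: LiOH, THF/MeOH/H2O, 40 °C; then cold 1 M HCl to pH 4
Reagents that add atoms: lithium hydroxide, [Li+].[OH-]
Why: Saponification of the methyl ester, in which the β-aryloxycinnamate, a vinylogous carbonate and a poor Michael acceptor, is attacked by hydroxide at the ester carbonyl, and cold, mild acidification avoids protonation at the α-carbon and loss of CO2.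

Step 8
Reactants: 15 (Z)-3-[3-(benzyloxy)-5-methoxy-2-(2-methylbut-3-en-2-yl)phenoxy]-3-[4-(benzyloxy)phenyl]prop-2-enoic acid
Product: 17 7-(benzyloxy)-2-[4-(benzyloxy)phenyl]-5-methoxy-8-(2-methylbut-3-en-2-yl)-4H-chromen-4-one, via mixed trifluoroacetic anhydride 16 (not isolated)
Conditions: (CF3CO)2O (1.5 equiv), CH2Cl2, 0 °C to rt
Reagents that add atoms: none
Why: The acid is converted by (CF3CO)2O into mixed anhydride 16, whose acyl carbon (as the anhydride or as the derived acylium ion, stabilised by O1 as a vinylogous oxocarbenium ion) is attacked by C4a, the ring carbon ortho to O1 and to the 5-methoxy group and para to the 7-benzyloxy group, and loss of the proton from the arenium ion restores ring A. The closest known reaction type is the cyclisation of β-aryloxycinnamic acids to flavones, run here as an intramolecular Friedel–Crafts acylation through a mixed trifluoroacetic anhydride in place of strong mineral acid. Ring C closes as a six-membered ring by electrophilic aromatic substitution, the C4–C4a bond forming by 6-exo attack at the acyl carbon with the C4a–C8a bond of ring A inside the new ring. No stereocentre is formed, and the enol ether geometry is erased because the oxocarbenium form has a single C2–C3 bond that rotates, so E and Z acids should give the same flavone. The step needs site selectivity, which the substrate secures because the tether from O1 reaches only C4a and C8 and C8 already carries the quaternary 2-methylbut-3-en-2-yl group. It also needs chemoselectivity: the monosubstituted vinyl group, which could give only a secondary cation, and the benzyl ethers should survive CF3CO2H in CH2Cl2 at 0 °C, and the ring is activated enough that no stronger acid is required.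

Step 9
Reactants: 17 7-(benzyloxy)-2-[4-(benzyloxy)phenyl]-5-methoxy-8-(2-methylbut-3-en-2-yl)-4H-chromen-4-one
Product: 20 7-(benzyloxy)-2-[4-(benzyloxy)phenyl]-3-hydroxy-5-methoxy-8-(2-methylbut-3-en-2-yl)-4H-chromen-4-one, via 3-lithioflavone 18 (not isolated), via lithium trimethoxyborate 19 (not isolated)
Conditions: LiN(i-Pr)2 (1.3 equiv), THF, −78 °C; B(OMe)3, −78 to 0 °C; AcOH, 30% aq. H2O2, 0 °C to rt
Reagents that add atoms: hydrogen peroxide, OO
Why: Deprotonation of the flavone at C3 by the amide base (known C3 lithiation of 5-alkoxyflavones, helped by coordination to the C4 carbonyl), trapping with B(OMe)3 and oxidative 1,2-shift of the borate with H2O2 (boronate oxidation) should deliver the flavonol without touching the benzyl ethers or the alkene.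

Step 10
Reactants: 20 7-(benzyloxy)-2-[4-(benzyloxy)phenyl]-3-hydroxy-5-methoxy-8-(2-methylbut-3-en-2-yl)-4H-chromen-4-one
Product: 21 3,5,7-trihydroxy-2-(4-hydroxyphenyl)-8-(2-methylbut-3-en-2-yl)-4H-chromen-4-one
Conditions: BCl3 (8 equiv), C6HMe5 (8 equiv), CH2Cl2, −78 to 0 °C; MeOH, then aq. work-up
Reagents that add atoms: none
Why: BCl3 cleaves aryl benzyl ethers at −78 °C while C6HMe5 traps the benzyl cation by Friedel–Crafts alkylation, and on warming the 5-methoxy group is cleaved through the boron chelate with the C4 carbonyl (chloride attack on the methyl carbon), a known Lewis-acid ether cleavage under which a monosubstituted alkene, able to give only a secondary cation, should persist.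

**Compound list**

1 | 2',6'-dihydroxy-4'-methoxyacetophenone | CC(=O)c1c(O)cc(OC)cc1O | starting material
2 | 2-acetyl-5-methoxy-1,3-phenylene di-tert-butyl dicarbonate | CC(=O)c1c(OC(=O)OC(C)(C)C)cc(OC)cc1OC(=O)OC(C)(C)C | intermediate
3 | methyllithium | [Li]C | starting material
4 | vinylmagnesium bromide | C=C[Mg]Br | starting material
5 | lithium 2-[2,6-bis(tert-butoxycarbonyloxy)-4-methoxyphenyl]propan-2-olate | [Li]OC(C)(C)c1c(OC(=O)OC(C)(C)C)cc(OC)cc1OC(=O)OC(C)(C)C | intermediate (not isolated)
6 | lithium 3-(tert-butoxycarbonyloxy)-2-[2-(tert-butoxycarbonyloxy)propan-2-yl]-5-methoxyphenolate | [Li]Oc1cc(OC)cc(OC(=O)OC(C)(C)C)c1C(C)(C)OC(=O)OC(C)(C)C | intermediate (not isolated)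
7 | tert-butyl [3-methoxy-5-oxo-6-(propan-2-ylidene)cyclohexa-1,3-dien-1-yl] carbonate (ortho-quinone methide) | CC(C)=C1C(=O)C=C(OC)C=C1OC(=O)OC(C)(C)C | intermediate (not isolated)
8 | tert-butyl [3-hydroxy-5-methoxy-2-(2-methylbut-3-en-2-yl)phenyl] carbonate | C=CC(C)(C)c1c(O)cc(OC)cc1OC(=O)OC(C)(C)C | intermediate
9 | tert-butyl [3-(benzyloxy)-5-methoxy-2-(2-methylbut-3-en-2-yl)phenyl] carbonate | C=CC(C)(C)c1c(OCc2ccccc2)cc(OC)cc1OC(=O)OC(C)(C)C | intermediate
10 | 3-(benzyloxy)-5-methoxy-2-(2-methylbut-3-en-2-yl)phenol | C=CC(C)(C)c1c(O)cc(OC)cc1OCc1ccccc1 | intermediate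
11 | 1-(benzyloxy)-4-iodobenzene | Ic1ccc(OCc2ccccc2)cc1 | starting material
12 | methyl propiolate | C#CC(=O)OC | starting material
13 | methyl 3-[4-(benzyloxy)phenyl]prop-2-ynoate | COC(=O)C#Cc1ccc(OCc2ccccc2)cc1 | intermediate
14 | methyl (Z)-3-[3-(benzyloxy)-5-methoxy-2-(2-methylbut-3-en-2-yl)phenoxy]-3-[4-(benzyloxy)phenyl]prop-2-enoate | COC(=O)/C=C(\Oc1cc(OC)cc(OCc2ccccc2)c1C(C)(C)C=C)c1ccc(OCc2ccccc2)cc1 | intermediate
15 | (Z)-3-[3-(benzyloxy)-5-methoxy-2-(2-methylbut-3-en-2-yl)phenoxy]-3-[4-(benzyloxy)phenyl]prop-2-enoic acid | OC(=O)/C=C(\Oc1cc(OC)cc(OCc2ccccc2)c1C(C)(C)C=C)c1ccc(OCc2ccccc2)cc1 | intermediate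
16 | (Z)-3-[3-(benzyloxy)-5-methoxy-2-(2-methylbut-3-en-2-yl)phenoxy]-3-[4-(benzyloxy)phenyl]prop-2-enoic trifluoroacetic anhydride | O=C(OC(=O)C(F)(F)F)/C=C(\Oc1cc(OC)cc(OCc2ccccc2)c1C(C)(C)C=C)c1ccc(OCc2ccccc2)cc1 | intermediate (not isolated)
17 | 7-(benzyloxy)-2-[4-(benzyloxy)phenyl]-5-methoxy-8-(2-methylbut-3-en-2-yl)-4H-chromen-4-one | C=CC(C)(C)c1c(OCc2ccccc2)cc(OC)c2c(=O)cc(-c3ccc(OCc4ccccc4)cc3)oc12 | intermediate
18 | 7-(benzyloxy)-2-[4-(benzyloxy)phenyl]-3-lithio-5-methoxy-8-(2-methylbut-3-en-2-yl)-4H-chromen-4-one | C=CC(C)(C)c1c(OCc2ccccc2)cc(OC)c2c(=O)c([Li])c(-c3ccc(OCc4ccccc4)cc3)oc12 | intermediate (not isolated)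
19 | lithium {7-(benzyloxy)-2-[4-(benzyloxy)phenyl]-5-methoxy-8-(2-methylbut-3-en-2-yl)-4-oxo-4H-chromen-3-yl}trimethoxyborate | [Li+].C=CC(C)(C)c1c(OCc2ccccc2)cc(OC)c2c(=O)c([B-](OC)(OC)OC)c(-c3ccc(OCc4ccccc4)cc3)oc12 | intermediate (not isolated)
20 | 7-(benzyloxy)-2-[4-(benzyloxy)phenyl]-3-hydroxy-5-methoxy-8-(2-methylbut-3-en-2-yl)-4H-chromen-4-one | C=CC(C)(C)c1c(OCc2ccccc2)cc(OC)c2c(=O)c(O)c(-c3ccc(OCc4ccccc4)cc3)oc12 | intermediate
21 | 3,5,7-trihydroxy-2-(4-hydroxyphenyl)-8-(2-methylbut-3-en-2-yl)-4H-chromen-4-one | C=CC(C)(C)c1c(O)cc(O)c2c(=O)c(O)c(-c3ccc(O)cc3)oc12 | target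

**Step count**

Total step count: 10. Longest linear sequence: 9 steps (steps 1 to 4 and 6 to 10 from compound 1); step 5 is the side branch.

**Steps most likely to fail**

Step 8. The cyclisation may be diverted in three ways. The acid released may protonate the vinyl group and start cation chemistry next to the benzyloxy oxygen. The β-aryloxyacrylic acid may be protonated at the α-carbon and lose CO2 before it is activated. Ring A may be trifluoroacetylated instead of acylated intramolecularly. The fallback closes ring C in the opposite bond order (C4–C4a first, O1–C2 last); it sets out from phenol 10 and comes back at flavone 17, so it also avoids steps 5 to 7. Ortho-formylation of 10 through its magnesium phenoxide (MgCl2, Et3N, paraformaldehyde, MeCN, reflux), which can only take place at the one free position ortho to the hydroxyl, should give 4-(benzyloxy)-2-hydroxy-6-methoxy-3-(2-methylbut-3-en-2-yl)benzaldehyde F1. Addition of the lithium acetylide made from commercial 1-(benzyloxy)-4-ethynylbenzene (n-BuLi, THF, −78 °C, 2.2 equiv so that the phenoxide is formed first) should give racemic 1-[4-(benzyloxy)-2-hydroxy-6-methoxy-3-(2-methylbut-3-en-2-yl)phenyl]-3-[4-(benzyloxy)phenyl]prop-2-yn-1-ol F2. Oxidation with MnO2 in CH2Cl2 should give 1-[4-(benzyloxy)-2-hydroxy-6-methoxy-3-(2-methylbut-3-en-2-yl)phenyl]-3-[4-(benzyloxy)phenyl]prop-2-yn-1-one F3. DMAP-catalysed 6-endo addition of the phenol to the ynone in DMF, the known flavone closure of ortho-hydroxyaryl ynones, should then give 17.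

Step 2. MeLi may enolise the hindered, twisted ketone or attack a carbonate instead of the carbonyl, and the quinone methide may tautomerise to the isopropenylphenol by hydrogen shift before the vinyl group adds. The fallback introduces the methyl group before the carbonates; it sets out from acetophenone 1 and comes back at alkoxide 5 of step 2. Excess MeMgBr in THF adds to the unprotected ketone, which as its magnesium bis-phenoxide chelate is planar and open on both faces, to give 2-(2-hydroxypropan-2-yl)-5-methoxybenzene-1,3-diol F4. Selective acylation of the two phenols (Boc2O, DMAP cat., THF, 0 °C; the tertiary alcohol does not react) should give 2-(2-hydroxypropan-2-yl)-5-methoxy-1,3-phenylene di-tert-butyl dicarbonate F5. Deprotonation of F5 with LiN(SiMe3)2 at −78 °C gives lithium alkoxide 5, and addition of vinylMgBr with warming continues through 6 and 7 to 8 as in the main route.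

Step 10. The 5-O-methyl group may not be cleaved at temperatures the alkene tolerates, or the freed 7-hydroxyl may add to the neighbouring vinyl group under acid during the warm phase and close a dihydrofuran. The fallback separates the two cleavages and removes the methyl group while O7 is still benzylated; it sets out from 20 and comes back at target 21. MgI2 etherate in THF/toluene at 60 °C cleaves only the methyl ether held in the magnesium chelate with the C4 carbonyl, by iodide attack on the methyl carbon, and should give 7-(benzyloxy)-2-[4-(benzyloxy)phenyl]-3,5-dihydroxy-8-(2-methylbut-3-en-2-yl)-4H-chromen-4-one F6. The two benzyl ethers are then removed with BCl3 and C6HMe5 in CH2Cl2 kept at −78 °C throughout, to give 21.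

**Further compounds**

F1 | step 8 | 4-(benzyloxy)-2-hydroxy-6-methoxy-3-(2-methylbut-3-en-2-yl)benzaldehyde | O=Cc1c(O)c(C(C)(C)C=C)c(OCc2ccccc2)cc1OC
F2 | step 8 | 1-[4-(benzyloxy)-2-hydroxy-6-methoxy-3-(2-methylbut-3-en-2-yl)phenyl]-3-[4-(benzyloxy)phenyl]prop-2-yn-1-ol (racemic) | OC(C#Cc1ccc(OCc2ccccc2)cc1)c1c(O)c(C(C)(C)C=C)c(OCc2ccccc2)cc1OC
F3 | step 8 | 1-[4-(benzyloxy)-2-hydroxy-6-methoxy-3-(2-methylbut-3-en-2-yl)phenyl]-3-[4-(benzyloxy)phenyl]prop-2-yn-1-one | O=C(C#Cc1ccc(OCc2ccccc2)cc1)c1c(O)c(C(C)(C)C=C)c(OCc2ccccc2)cc1OC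
F4 | step 2 | 2-(2-hydroxypropan-2-yl)-5-methoxybenzene-1,3-diol | CC(C)(O)c1c(O)cc(OC)cc1O
F5 | step 2 | 2-(2-hydroxypropan-2-yl)-5-methoxy-1,3-phenylene di-tert-butyl dicarbonate | CC(C)(O)c1c(OC(=O)OC(C)(C)C)cc(OC)cc1OC(=O)OC(C)(C)C
F6 | step 10 | 7-(benzyloxy)-2-[4-(benzyloxy)phenyl]-3,5-dihydroxy-8-(2-methylbut-3-en-2-yl)-4H-chromen-4-one | C=CC(C)(C)c1c(OCc2ccccc2)cc(O)c2c(=O)c(O)c(-c3ccc(OCc4ccccc4)cc3)oc12
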